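Tetralin numbering is used (C1 bears the syringyl ring C; ring A is the fused arene, ring B the carbocycle). Ring B is cut at C2–C3 and C4–C4a, which releases C3, C4 and the C3 hydroxymethyl group as plain allyl alcohol. The feature exploited is the vicinal CH2OH pair on C2 and C3: it is a masked 2-alkoxytetrahydrofuran, so allyl alcohol can be tethered as an acetal to the C2 side-chain carbon. The precursor is an enantiopure 2-bromo-3,3-diarylpropanal diallyl acetal with bromine at the future C4a. One nickel-catalysed reductive cascade (5-exo radical cyclisation, then aryl–alkyl coupling) closes both rings and relays C1 to C2 and C3.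

Key step: step 8

Assumption: the sense of induction in step 5 is taken from the accepted quadrant model of C2-symmetric bicyclooctadiene–rhodium catalysts ((R,R) ligand, acceptor bound through its alpha-Re face). If this enal responds in the opposite sense, the equally available (S,S) ligand is used and nothing else changes.

Step 1
Reactants: 1 2-bromo-5-hydroxy-4-methoxybenzaldehyde
Product: 2 5-(benzyloxy)-2-bromo-4-methoxybenzaldehyde
Conditions: BnBr, K2CO3, DMF, 60 °C
Reagents that add atoms: benzyl bromide, BrCc1ccccc1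
Why: Williamson ether synthesis on the only acidic OH gives a benzyl ether that should survive every later step and leave by hydrogenolysis at the end.

Step 2
Reactants: 2 5-(benzyloxy)-2-bromo-4-methoxybenzaldehyde; 3 (triphenylphosphoranylidene)acetaldehyde
Product: 4 (E)-3-[5-(benzyloxy)-2-bromo-4-methoxyphenyl]prop-2-enal
Conditions: toluene, 90 °C
Reagents that add atoms: none
Why: Wittig olefination with the stabilised formyl ylide should give the (E)-enal, and the aryl bromide and the ethers are inert to it.

Step 3
Reactants: 5 4-bromo-2,6-dimethoxyphenol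
Product: 6 2-(benzyloxy)-5-bromo-1,3-dimethoxybenzene
Conditions: BnBr, K2CO3, DMF, 60 °C
Reagents that add atoms: benzyl bromide, BrCc1ccccc1
Why: Williamson ether synthesis masks the ring C phenol with the same group as ring A, so that one final operation frees both.

Step 4
Reactants: 6 2-(benzyloxy)-5-bromo-1,3-dimethoxybenzene
Product: 9 [4-(benzyloxy)-3,5-dimethoxyphenyl]boronic acid, via aryllithium 7 (not isolated), via lithium aryltriisopropoxyborate 8 (not isolated)
Conditions: n-BuLi, THF, −78 °C; B(OiPr)3, −78 °C to rt; 1 M aq HCl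
Reagents that add atoms: triisopropyl borate, CC(C)OB(OC(C)C)OC(C)C; water, O
Why: Bromine–lithium exchange at −78 °C is faster than any attack on the ethers, and borylation of the aryllithium followed by acidic hydrolysis is the standard boronic acid synthesis.

Step 5
Reactants: 4 (E)-3-[5-(benzyloxy)-2-bromo-4-methoxyphenyl]prop-2-enal; 9 [4-(benzyloxy)-3,5-dimethoxyphenyl]boronic acid
Product: 10 (3S)-3-[5-(benzyloxy)-2-bromo-4-methoxyphenyl]-3-[4-(benzyloxy)-3,5-dimethoxyphenyl]propanal
Conditions: [RhCl(C2H4)2]2 (1.5 mol %), (1R,4R)-2,5-diphenylbicyclo[2.2.2]octa-2,5-diene (3.3 mol %), KOH (cat.), MeOH/H2O 10:1, 50 °C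
Reagents that add atoms: none
Why: In this Hayashi–Miyaura asymmetric 1,4-addition the arylrhodium inserts the enal held in the open quadrant of the C2-symmetric diene through its alpha-Re/beta-Re face, which sets the future C1 as (S), while diene ligands favour 1,4- over 1,2-addition to enals and monovalent rhodium leaves the aryl bromide alone.

Step 6
Reactants: 10 (3S)-3,3-diarylpropanal (aryl groups as named in step 5); 11 allyloxytrimethylsilane
Product: 13 (3S)-1-(allyloxy)-3-[5-(benzyloxy)-2-bromo-4-methoxyphenyl]-3-[4-(benzyloxy)-3,5-dimethoxyphenyl]prop-1-ene (E/Z mixture), via diallyl acetal 12 (not isolated)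
Conditions: 11 (2.2 equiv), TMSOTf (5 mol %), CH2Cl2, −78 °C; then iPr2NEt (1.6 equiv), TMSOTf (1.3 equiv), −20 °C to rt
Reagents that add atoms: none
Why: Noyori acetalisation with the silyl ether is followed in the same flask by the TMSOTf/amine acetal-to-enol-ether elimination, in which only the protons alpha to the oxocarbenium ion are acidified, so the doubly benzylic stereocentre is untouched.

Step 7
Reactants: 13 (3S)-allyl enol ether (E/Z mixture); 14 allyl alcohol
Product: 15 (3S)-2-bromo-3-[5-(benzyloxy)-2-bromo-4-methoxyphenyl]-3-[4-(benzyloxy)-3,5-dimethoxyphenyl]propanal diallyl acetal (both C2 epimers)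
Conditions: NBS, 14 (3 equiv), CH2Cl2, −78 to −20 °C
Reagents that add atoms: N-bromosuccinimide, O=C1CCC(=O)N1Br
Why: In this Ueno–Stork haloacetalisation the enol ether takes up electrophilic bromine far faster than the terminal alkenes or the arenes and allyl alcohol traps the oxocarbenium ion, and both bromide epimers are usable because that centre becomes planar in step 8.

Step 8
Reactants: 15 (3S)-2-bromo-3,3-diarylpropanal diallyl acetal (both C2 epimers)
Product: 16 (3aR,9S,9aR)-7-(benzyloxy)-9-[4-(benzyloxy)-3,5-dimethoxyphenyl]-6-methoxy-1-(prop-2-enyloxy)-1,3,3a,4,9,9a-hexahydronaphtho[2,3-c]furan (anomeric centre not defined)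
Conditions: NiBr2(dme) (15 mol %), 4,4'-di-tert-butyl-2,2'-bipyridine (18 mol %), NaI (25 mol %), Zn dust (3 equiv), DMA (0.02 M), 40 °C
Reagents that add atoms: none
Why: Zerovalent nickel inserts into the ring A C–Br bond while a monovalent nickel species abstracts the secondary bromine, the C2 radical adds to the inner carbon of one allyl group, the primary C4 radical is caught by the arylnickel bromide of the same molecule, and reductive elimination from trivalent nickel forms C4–C4a before zinc returns nickel to low valence. The closest known reaction type is the nickel-catalysed reductive cyclisation/cross-coupling cascade of Ueno–Stork haloacetals with aryl halides (cross-electrophile coupling), run here fully intramolecularly. The tetrahydrofuran closes 5-exo-trig, which forces C2 to bond to the substituted alkene carbon C3 against the normal terminal preference of radical addition, and ring B closes by C(sp2)–C(sp3) reductive elimination from a seven-membered nickelacycle. C3 is set relative to C2 by the chair-like transition state, in which the bulky diarylmethyl group on the radical carbon lies pseudo-equatorial and trans to the developing CH2 radical (trans ring fusion); C2 is set relative to C1 because the radical holds C1–H next to the acetal carbon and the alkene approaches anti to ring C with ring A gauche, the arrangement that leads to the all-equatorial tetralin; the acetal carbon becomes stereogenic only here and is erased in step 9. Because the two allyloxy groups are diastereotopic and not preset, every radical can pick the allyl group that fits the face chosen by C1, so no mismatched acetal epimer exists. The step needs cyclisation to outrun reduction or beta-alkoxy elimination at C2 and needs aryl–alkyl rather than aryl–aryl coupling, which the fast haloacetal 5-exo closure, the impossibility of a direct four-membered coupling and high dilution should secure.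

Step 9
Reactants: 16 hexahydronaphtho[2,3-c]furan allyl acetal
Product: 18 [(1S,2R,3R)-7-(benzyloxy)-1-[4-(benzyloxy)-3,5-dimethoxyphenyl]-6-methoxy-1,2,3,4-tetrahydronaphthalene-2,3-diyl]dimethanol, via lactol 17 (not isolated)
Conditions: TsOH·H2O (20 mol %), THF/H2O 4:1, 50 °C; then NaBH4, 0 °C
Reagents that add atoms: water, O
Why: Acid hydrolysis of the cyclic acetal gives the lactol, whose open hydroxy aldehyde form is reduced by borohydride, and C2, although alpha to the transient aldehyde, already holds the more stable equatorial trans,trans configuration, so equilibration cannot harm it.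

Step 10
Reactants: 18 bis(benzyl ether) diol
Product: 19 5-methoxy-(+)-isolariciresinol
Conditions: H2 (1 atm), Pd/C, MeOH/EtOAc, rt
Reagents that add atoms: none
Why: Catalytic hydrogenolysis cleaves both O-benzyl bonds, no other benzylic C–O bond is present, and the three stereocentres are not touched.

Compound list
1 | 2-bromo-5-hydroxy-4-methoxybenzaldehyde | O=Cc1cc(O)c(OC)cc1Br | starting material
2 | 5-(benzyloxy)-2-bromo-4-methoxybenzaldehyde | O=Cc1cc(OCc2ccccc2)c(OC)cc1Br | intermediate
3 | (triphenylphosphoranylidene)acetaldehyde | O=CC=P(c1ccccc1)(c1ccccc1)c1ccccc1 | starting material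
4 | (E)-3-[5-(benzyloxy)-2-bromo-4-methoxyphenyl]prop-2-enal | O=C/C=C/c1cc(OCc2ccccc2)c(OC)cc1Br | intermediate
5 | 4-bromo-2,6-dimethoxyphenol | COc1cc(Br)cc(OC)c1O | starting material
6 | 2-(benzyloxy)-5-bromo-1,3-dimethoxybenzene | COc1cc(Br)cc(OC)c1OCc1ccccc1 | intermediate
7 | [4-(benzyloxy)-3,5-dimethoxyphenyl]lithium (not isolated) | COc1cc([Li])cc(OC)c1OCc1ccccc1 | intermediate
8 | lithium [4-(benzyloxy)-3,5-dimethoxyphenyl]triisopropoxyborate (not isolated) | [Li+].COc1cc(cc(OC)c1OCc1ccccc1)[B-](OC(C)C)(OC(C)C)OC(C)C | intermediate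
9 | [4-(benzyloxy)-3,5-dimethoxyphenyl]boronic acid | COc1cc(B(O)O)cc(OC)c1OCc1ccccc1 | intermediate
10 | (3S)-3-[5-(benzyloxy)-2-bromo-4-methoxyphenyl]-3-[4-(benzyloxy)-3,5-dimethoxyphenyl]propanal | O=CC[C@H](c1cc(OCc2ccccc2)c(OC)cc1Br)c1cc(OC)c(OCc2ccccc2)c(OC)c1 | intermediate
11 | allyloxytrimethylsilane | C=CCO[Si](C)(C)C | starting material
12 | diallyl acetal of 10, (3S) (not isolated) | C=CCOC(OCC=C)C[C@H](c1cc(OCc2ccccc2)c(OC)cc1Br)c1cc(OC)c(OCc2ccccc2)c(OC)c1 | intermediate
13 | (3S)-1-(allyloxy)-3-[5-(benzyloxy)-2-bromo-4-methoxyphenyl]-3-[4-(benzyloxy)-3,5-dimethoxyphenyl]prop-1-ene, E/Z mixture | C=CCOC=C[C@H](c1cc(OCc2ccccc2)c(OC)cc1Br)c1cc(OC)c(OCc2ccccc2)c(OC)c1 | intermediate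
14 | allyl alcohol | C=CCO | starting material
15 | (3S)-2-bromo-3-[5-(benzyloxy)-2-bromo-4-methoxyphenyl]-3-[4-(benzyloxy)-3,5-dimethoxyphenyl]propanal diallyl acetal, both C2 epimers | C=CCOC(OCC=C)C(Br)[C@H](c1cc(OCc2ccccc2)c(OC)cc1Br)c1cc(OC)c(OCc2ccccc2)c(OC)c1 | intermediate
16 | (3aR,9S,9aR)-7-(benzyloxy)-9-[4-(benzyloxy)-3,5-dimethoxyphenyl]-6-methoxy-1-(prop-2-enyloxy)-1,3,3a,4,9,9a-hexahydronaphtho[2,3-c]furan, anomeric centre not defined | COc1cc2c(cc1OCc1ccccc1)[C@H](c1cc(OC)c(OCc3ccccc3)c(OC)c1)[C@H]1C(OCC=C)OC[C@@H]1C2 | intermediate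
17 | (3aR,9S,9aR)-7-(benzyloxy)-9-[4-(benzyloxy)-3,5-dimethoxyphenyl]-6-methoxy-1,3,3a,4,9,9a-hexahydronaphtho[2,3-c]furan-1-ol (lactol, not isolated) | COc1cc2c(cc1OCc1ccccc1)[C@H](c1cc(OC)c(OCc3ccccc3)c(OC)c1)[C@H]1C(O)OC[C@@H]1C2 | intermediate
18 | [(1S,2R,3R)-7-(benzyloxy)-1-[4-(benzyloxy)-3,5-dimethoxyphenyl]-6-methoxy-1,2,3,4-tetrahydronaphthalene-2,3-diyl]dimethanol | COc1cc2c(cc1OCc1ccccc1)[C@H](c1cc(OC)c(OCc3ccccc3)c(OC)c1)[C@@H](CO)[C@H](CO)C2 | intermediate
19 | 5-methoxy-(+)-isolariciresinol, (6R,7R,8S)-8-(4-hydroxy-3,5-dimethoxyphenyl)-6,7-bis(hydroxymethyl)-3-methoxy-5,6,7,8-tetrahydronaphthalen-2-ol | COc1cc2c(cc1O)[C@H](c1cc(OC)c(O)c(OC)c1)[C@@H](CO)[C@H](CO)C2 | target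

Total step count: 10. Longest linear sequence: 8 steps (1, 2, 5, 6, 7, 8, 9, 10).

Steps most likely to fail

Step 8. The cascade may stall in three ways. Nickel may insert only slowly into the hindered, electron-rich aryl bromide. Hydrogen abstraction or reductive beta-alkoxy elimination may occur before ring B closes. The radical addition may also show poor facial selectivity with respect to C1. The fallback sets out from 13 and comes back at 16, and it makes the two bonds one after the other. Enol ether 13 is treated with N-iodosuccinimide and allyl alcohol (CH2Cl2, −78 °C) to give the (3S)-2-iodo diallyl acetal F1. Et3B/air at −78 °C then triggers an iodine-atom-transfer 5-exo cyclisation to the trans-3,4-disubstituted 4-(iodomethyl)tetrahydrofuran F2. The low temperature should sharpen facial selectivity, and diastereomers can be separated at this stage. Zn dust/LiCl (THF) inserts only into the primary C–I bond to give the alkylzinc iodide F3. An intramolecular Negishi coupling with the aryl bromide (Pd(OAc)2, SPhos, THF, 50 °C) closes ring B to 16.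

Step 5. The ortho bromine and the para methoxy donor may slow insertion, the electron-rich boronic acid may protodeboronate, 1,2-addition may compete, or enantioselectivity may erode. The fallback sets out from 2 and 6 and comes back at 10, and it replaces catalysis by an auxiliary-controlled cuprate addition.
- Knoevenagel–Doebner condensation of 2 with malonic acid (pyridine, piperidine, 100 °C) passes through the arylidenemalonic acid F4 and gives the (E)-cinnamic acid F5.
- Pivaloyl chloride/Et3N converts it into the mixed pivalic anhydride F6, which acylates (R)-4-phenyloxazolidin-2-one (LiCl, THF) to the N-enoyl imide F7.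
- Bromide 6 and Mg give the arylmagnesium bromide F8. With CuBr·SMe2 (THF, −40 °C) it adds to the chelated s-cis imide from the face opposite the 4-phenyl group (the beta-Re face) to give the (3S) adduct F9.
- LiBH4 releases the auxiliary and gives the (3S)-3,3-diarylpropan-1-ol F10, and Dess–Martin oxidation returns aldehyde 10.

Step 6. The elimination may stay incomplete, the allyl vinyl ether may undergo a [3,3]-sigmatropic shift, or it may hydrolyse during isolation. The fallback sets out from 10 and comes back at 15, so step 7 is bypassed as well, and it introduces bromine at the aldehyde level by enamine catalysis. Racemic 2-[diphenyl(trimethylsilyloxy)methyl]pyrrolidine (cat.) and 4,4-dibromo-2,6-di-tert-butylcyclohexa-2,5-dienone (CH2Cl2, −40 °C) give the (3S)-2-bromo aldehyde F11. This is acetalised at once with 11 (2.2 equiv) and catalytic TMSOTf at −78 °C to give 15.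

Further compounds
F1 | step 8 | (3S)-2-iodo-3-[5-(benzyloxy)-2-bromo-4-methoxyphenyl]-3-[4-(benzyloxy)-3,5-dimethoxyphenyl]propanal diallyl acetal, both C2 epimers | C=CCOC(OCC=C)C(I)[C@H](c1cc(OCc2ccccc2)c(OC)cc1Br)c1cc(OC)c(OCc2ccccc2)c(OC)c1
F2 | step 8 | 2-(allyloxy)-3-[(S)-diarylmethyl]-4-(iodomethyl)tetrahydrofuran, 3,4-trans, anomeric centre not defined | C=CCOC1OC[C@H](CI)[C@H]1[C@H](c1cc(OCc2ccccc2)c(OC)cc1Br)c1cc(OC)c(OCc2ccccc2)c(OC)c1
F3 | step 8 | alkylzinc iodide derived from F2 | C=CCOC1OC[C@H](C[Zn]I)[C@H]1[C@H](c1cc(OCc2ccccc2)c(OC)cc1Br)c1cc(OC)c(OCc2ccccc2)c(OC)c1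
F4 | step 5 | 2-{[5-(benzyloxy)-2-bromo-4-methoxyphenyl]methylidene}propanedioic acid | OC(=O)C(=Cc1cc(OCc2ccccc2)c(OC)cc1Br)C(O)=O
F5 | step 5 | (E)-3-[5-(benzyloxy)-2-bromo-4-methoxyphenyl]prop-2-enoic acid | OC(=O)/C=C/c1cc(OCc2ccccc2)c(OC)cc1Br
F6 | step 5 | mixed anhydride of F5 and pivalic acid | CC(C)(C)C(=O)OC(=O)/C=C/c1cc(OCc2ccccc2)c(OC)cc1Br
F7 | step 5 | (4R)-3-{(E)-3-[5-(benzyloxy)-2-bromo-4-methoxyphenyl]prop-2-enoyl}-4-phenyloxazolidin-2-one | O=C(/C=C/c1cc(OCc2ccccc2)c(OC)cc1Br)N1[C@H](c2ccccc2)COC1=O
F8 | step 5 | [4-(benzyloxy)-3,5-dimethoxyphenyl]magnesium bromide | COc1cc([Mg]Br)cc(OC)c1OCc1ccccc1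
F9 | step 5 | (4R)-3-{(3S)-3-[5-(benzyloxy)-2-bromo-4-methoxyphenyl]-3-[4-(benzyloxy)-3,5-dimethoxyphenyl]propanoyl}-4-phenyloxazolidin-2-one | O=C(C[C@H](c1cc(OCc2ccccc2)c(OC)cc1Br)c1cc(OC)c(OCc2ccccc2)c(OC)c1)N1[C@H](c2ccccc2)COC1=O
F10 | step 5 | (3S)-3-[5-(benzyloxy)-2-bromo-4-methoxyphenyl]-3-[4-(benzyloxy)-3,5-dimethoxyphenyl]propan-1-ol | OCC[C@H](c1cc(OCc2ccccc2)c(OC)cc1Br)c1cc(OC)c(OCc2ccccc2)c(OC)c1
F11 | step 6 | (3S)-2-bromo-3-[5-(benzyloxy)-2-bromo-4-methoxyphenyl]-3-[4-(benzyloxy)-3,5-dimethoxyphenyl]propanal, both C2 epimers | O=CC(Br)[C@H](c1cc(OCc2ccccc2)c(OC)cc1Br)c1cc(OC)c(OCc2ccccc2)c(OC)c1
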